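**Retrosynthetic overview**
1. Target 11 ⇒ cut the ring B C–CO2H bond; it is made last by a new magnesium-templated ortho C–H carboxylation of phenol 8 with CO2.
2. Phenol 8 ⇒ cut the depside ester C–O bond: hindered ring A acid chloride 7 plus symmetric divarinol 1 (two equivalent OH groups).
3. Ring A acid 6 ⇒ aryl bromide 3 (Li–Br exchange, CO2) ⇒ dimethyl ether 2 ⇒ divarinol 1.
4. No ring is built: both benzene rings come ready-made from divarinol 1; ring A is elaborated first, ring B is attached next and carboxylated last.

Assumption: the target has no stereocentre or stereoaxis (it is achiral), so "single enantiomer" is read as the one structure drawn, and 5-propylbenzene-1,3-diol (divarinol) is taken as commercially available.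

**Route**

Step 1
Reactants: 1 5-propylbenzene-1,3-diol (divarinol)
Product: 2 1,3-dimethoxy-5-propylbenzene
Conditions: MeI (2.5 equiv), K2CO3 (3 equiv), acetone, reflux
Reagents that add atoms: iodomethane, CI
Why: Williamson ether synthesis, in which both phenoxides formed with K2CO3 are methylated by SN2 attack on MeI; no stereocentre is formed.

Step 2
Reactants: 2 1,3-dimethoxy-5-propylbenzene
Product: 3 2-bromo-1,5-dimethoxy-3-propylbenzene
Conditions: NBS (1.0 equiv), MeCN, 0 °C to rt
Reagents that add atoms: N-bromosuccinimide, O=C1CCC(=O)N1Br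
Why: Electrophilic aromatic bromination, which in 3,5-dimethoxyalkylbenzenes goes once to the carbon para to one OMe and ortho to the other (beside the alkyl group) and leaves the carbon between the two OMe groups alone.

Step 3
Reactants: 3 2-bromo-1,5-dimethoxy-3-propylbenzene
Product: 6 2,4-dimethoxy-6-propylbenzoic acid, via aryllithium 4 (not isolated), via lithium carboxylate 5 (not isolated)
Conditions: n-BuLi (1.05 equiv), THF, −78 °C; CO2 (gas), −78 °C to rt; then 1 M HCl
Reagents that add atoms: carbon dioxide, O=C=O
Why: Lithium–bromine exchange followed by carboxylation; exchange at −78 °C is far faster than ortho-lithiation between the OMe groups, so CO2 is fixed exactly where bromine stood and acid work-up frees the acid.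

Step 4
Reactants: 6 2,4-dimethoxy-6-propylbenzoic acid
Product: 7 2,4-dimethoxy-6-propylbenzoyl chloride
Conditions: (COCl)2 (1.5 equiv), DMF (cat.), CH2Cl2, 0 °C to rt; evaporate and use crude
Reagents that add atoms: oxalyl chloride, O=C(Cl)C(Cl)=O
Why: Acid chloride formation with oxalyl chloride under DMF catalysis (Vilsmeier-type activation) runs at room temperature and does not touch the aryl methyl ethers.

Step 5
Reactants: 7 2,4-dimethoxy-6-propylbenzoyl chloride; 1 5-propylbenzene-1,3-diol (divarinol)
Product: 8 3-hydroxy-5-propylphenyl 2,4-dimethoxy-6-propylbenzoate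
Conditions: 1 (3 equiv), Et3N (1.5 equiv), DMAP (10 mol%), THF, 0 °C to rt; excess 1 recovered on silica
Reagents that add atoms: none
Why: DMAP-catalysed O-acylation of a phenol (nucleophilic acyl substitution); the two OH groups of 1 are equivalent by symmetry, the threefold excess keeps the diester low, and basic conditions favour O- over C-acylation.

Step 6
Reactants: 8 3-hydroxy-5-propylphenyl 2,4-dimethoxy-6-propylbenzoate
Product: 11 4-[(2,4-dimethoxy-6-propylbenzoyl)oxy]-2-hydroxy-6-propylbenzoic acid, via chloromagnesium phenoxide 9 (not isolated), via magnesium salicylate 10 (not isolated)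
Conditions: MgCl2 (anhydrous, 3 equiv), Et3N (6 equiv), CO2 (20 bar), dry MeCN, 90 °C, autoclave; then 1 M HCl, 0 °C
Reagents that add atoms: carbon dioxide, O=C=O
Why: Proposed new method: a magnesium-templated ortho C–H carboxylation of a monohydric phenol with CO2, in which MgCl2/Et3N turns the phenol into chloromagnesium phenoxide 9, the Lewis-acidic Mg2+ centre binds CO2 and delivers it to the ortho carbon through a six-membered transition state (Kolbe–Schmitt-type attack), Et3N rearomatises the cyclohexadienone, and the O,O-chelated magnesium salicylate 10 is the thermodynamic sink that pulls the otherwise unfavourable equilibrium; attack is expected at the ortho carbon between OH and propyl (para to the ester oxygen) because the other ortho carbon sits beside the bulky, twisted 2,6-disubstituted aroyloxy group and orcinol-type rings are carboxylated beside the alkyl group, the para carbon is out of reach of the chelate, a second carboxylation is shut off by the new electron-poor carboxylate, and the doubly ortho-substituted aryl ester is too hindered for attack by Et3N or phenoxide; the closest known reaction types are the MgCl2/Et3N ortho-formylation of phenols with paraformaldehyde, the MgCl2/Et3N carboxylation of ketones with CO2 and the carboxylation of resorcinols with methyl magnesium carbonate, none of which has been shown with CO2 on a simple phenol carrying an aryl ester; no stereocentre is formed.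

**Compound list**
1 | 5-propylbenzene-1,3-diol (divarinol) | CCCc1cc(O)cc(O)c1 | starting material
2 | 1,3-dimethoxy-5-propylbenzene | CCCc1cc(OC)cc(OC)c1 | intermediate
3 | 2-bromo-1,5-dimethoxy-3-propylbenzene | CCCc1cc(OC)cc(OC)c1Br | intermediate
4 | (2,4-dimethoxy-6-propylphenyl)lithium | CCCc1cc(OC)cc(OC)c1[Li] | intermediate
5 | lithium 2,4-dimethoxy-6-propylbenzoate | CCCc1cc(OC)cc(OC)c1C(=O)[O-].[Li+] | intermediate
6 | 2,4-dimethoxy-6-propylbenzoic acid | CCCc1cc(OC)cc(OC)c1C(=O)O | intermediate
7 | 2,4-dimethoxy-6-propylbenzoyl chloride | CCCc1cc(OC)cc(OC)c1C(=O)Cl | intermediate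
8 | 3-hydroxy-5-propylphenyl 2,4-dimethoxy-6-propylbenzoate | CCCc1cc(O)cc(OC(=O)c2c(CCC)cc(OC)cc2OC)c1 | intermediate
9 | chloromagnesium 3-[(2,4-dimethoxy-6-propylbenzoyl)oxy]-5-propylphenoxide | CCCc1cc(O[Mg]Cl)cc(OC(=O)c2c(CCC)cc(OC)cc2OC)c1 | intermediate
10 | magnesium 4-[(2,4-dimethoxy-6-propylbenzoyl)oxy]-2-oxido-6-propylbenzoate | CCCc1cc(OC(=O)c2c(CCC)cc(OC)cc2OC)cc([O-])c1C(=O)[O-].[Mg+2] | intermediate
11 | 4-[(2,4-dimethoxy-6-propylbenzoyl)oxy]-2-hydroxy-6-propylbenzoic acid | CCCc1cc(OC(=O)c2c(CCC)cc(OC)cc2OC)cc(O)c1C(=O)O | target

**Totals**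
Total step count: 6.
Longest linear sequence: 6 steps (1 → 2 → 3 → 6 → 7 → 8 → 11); divarinol 1 enters a second time in step 5 as bought material.

**Three steps most likely to fail, with fallbacks**

Step 6 (the new carboxylation). The risks are no conversion at a temperature the ester tolerates, or attack at the ortho carbon between the two oxygens. The fallback is the classical depside route, all known chemistry; it sets out from 1 and 7 and comes back at 11. Divarinol 1 is carboxylated with methyl magnesium carbonate (MeOMgOCO2Me, DMF, 120 °C), which gives the chelate magnesium 4-hydroxy-2-oxido-6-propylbenzoate F1. Work-up with 1 M HCl turns this into 2,4-dihydroxy-6-propylbenzoic acid F2. BnBr with KHCO3 in DMF at rt alkylates only the carboxylate and gives benzyl 2,4-dihydroxy-6-propylbenzoate F3. Acid chloride 7 with Et3N and DMAP in CH2Cl2 acylates the 4-OH, since the 2-OH is tied up in a hydrogen bond to the ester carbonyl, and gives benzyl 4-[(2,4-dimethoxy-6-propylbenzoyl)oxy]-2-hydroxy-6-propylbenzoate F4. Hydrogenolysis (H2, 10 wt% Pd/C, EtOAc, rt) removes the benzyl group without touching the aryl ester and gives 11.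

Step 5 (statistical mono-acylation with a hindered acid chloride). The risks are diester formation and a slow reaction that cannot be forced while 1 is in excess. The fallback is a protect–acylate–deprotect sequence; it sets out from 1 and comes back at 8. Divarinol 1 is mono-silylated with i-Pr3SiCl (1.0 equiv) and imidazole in DMF to give 3-propyl-5-{[tri(propan-2-yl)silyl]oxy}phenol F5; the bis-silyl ether and unreacted 1 separate easily and are recycled. With a single free OH, the acylation can be run 1:1 with 7 under forcing conditions (Et3N, DMAP, toluene, 80 °C) to give 3-propyl-5-{[tri(propan-2-yl)silyl]oxy}phenyl 2,4-dimethoxy-6-propylbenzoate F6. Buffered n-Bu4NF/AcOH in THF at 0 °C removes the silyl group, leaves the hindered ester intact and gives 8.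

Step 2 (bromination). The risks are a second bromination or some bromination between the OMe groups, giving mixtures that are hard to separate and that carry through the lithiation. The fallback replaces halogenation/metalation by formylation/oxidation; it sets out from 2 and comes back at 6, bypassing step 3 as well. Vilsmeier–Haack formylation of 2 (POCl3, DMF, 0 to 80 °C) gives the iminium ion [(2,4-dimethoxy-6-propylphenyl)methylidene]dimethylazanium F7. Aqueous NaOAc hydrolyses it to 2,4-dimethoxy-6-propylbenzaldehyde F8. Pinnick oxidation (NaClO2, NaH2PO4, 2-methyl-2-butene, t-BuOH/H2O, rt) gives acid 6.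

**Further compounds**
F1 | step 6 | magnesium 4-hydroxy-2-oxido-6-propylbenzoate | CCCc1cc(O)cc([O-])c1C(=O)[O-].[Mg+2]
F2 | step 6 | 2,4-dihydroxy-6-propylbenzoic acid (divaric acid) | CCCc1cc(O)cc(O)c1C(=O)O
F3 | step 6 | benzyl 2,4-dihydroxy-6-propylbenzoate | CCCc1cc(O)cc(O)c1C(=O)OCc1ccccc1
F4 | step 6 | benzyl 4-[(2,4-dimethoxy-6-propylbenzoyl)oxy]-2-hydroxy-6-propylbenzoate | CCCc1cc(OC(=O)c2c(CCC)cc(OC)cc2OC)cc(O)c1C(=O)OCc1ccccc1
F5 | step 5 | 3-propyl-5-{[tri(propan-2-yl)silyl]oxy}phenol | CCCc1cc(O)cc(O[Si](C(C)C)(C(C)C)C(C)C)c1
F6 | step 5 | 3-propyl-5-{[tri(propan-2-yl)silyl]oxy}phenyl 2,4-dimethoxy-6-propylbenzoate | CCCc1cc(O[Si](C(C)C)(C(C)C)C(C)C)cc(OC(=O)c2c(CCC)cc(OC)cc2OC)c1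
F7 | step 2 | [(2,4-dimethoxy-6-propylphenyl)methylidene]dimethylazanium (iminium ion) | CCCc1cc(OC)cc(OC)c1C=[N+](C)C
F8 | step 2 | 2,4-dimethoxy-6-propylbenzaldehyde | CCCc1cc(OC)cc(OC)c1C=O
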